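The decision to make is a temperature: the three flasks share one charge and one time, and they differ in how hot they are.

| setting | south | east | west | alpha | gamma | zeta |
|---|---|---|---|---|---|---|
| E | 0.67 M | 1.5 M | 1 M | 1.0 M | 1.0 M | 1.0 M |
| L | 2 M | 2 M | 3 M | 2.00 M | 2.00 M | 2.00 M |
| temperature | 85 °C | 110 °C | 85 °C | 110 °C | 130 °C | 90 °C |
| remark | run made earlier | run made earlier | run made earlier |  |  |  |
| time |  |  |  | 12 min | 12 min | 12 min |

- south (time / min: J / %): 3.00: 4; 8.00: 15; 15.0: 26; 30.0: 41
- east (time / min: J / %): 2.00: 20; 4.00: 33; 5.00: 40; 8.00: 51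
- west (time / min: J / %): 6.00: 16; 15.0: 35; 30.0: 54

(scatter of a reading: 1.5 percentage points)

- in percentages every species weighs as the E in it: one G counts as two
- steps thought possible: E + X -> G; L + X <-> Z; E + L -> J; E <-> X; L + Z -> Q; Z -> D

* the best flask by amount of J, in percent of the E charged; "all alike" if 1.5 percentage points covers them all (alpha / gamma / zeta / all alike)
* amount of J at the end, in percent of the E charged, alpha
* amount of J at the end, in percent of the E charged, gamma
* amount of J at the end, in percent of the E charged, zeta

Read the runs as E + L → J, first order in each. With [E] and [L] the charges, the rule is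

c = exp(k([L] − [E])t), J as a fraction of E charged = [L](c − 1)/([L]c − [E]).

Solved for k, the last west reading gives 0.00963 L mol⁻¹ min⁻¹ at 85 °C. The last south reading, at the same ratio of L to E but at lower concentrations, gives 0.00952 L mol⁻¹ min⁻¹, so a total order of two holds within the scatter. These two runs cannot separate the order in E from that in L, so first order in each remains an assumption. The last east reading gives the clock constant, the second-order rate constant of E + L → J at 110 °C: 0.0578 L mol⁻¹ min⁻¹.

Between those two temperatures k climbs 0.778 of a power of ten. Taking log k as straight in temperature, my own reckoning gives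

k at 130 °C = 0.242 L mol⁻¹ min⁻¹, k at 90 °C = 0.0138 L mol⁻¹ min⁻¹.

Now gamma in slow motion. In the first instants E is the limiting reagent, and E decays as if pseudo-first-order, with a half-life of 1.43 min. In the middle L sinks towards the 1.00 M that the charges leave, which stretches the half-life towards 2.86 min. By the end, 12 min holds 4.20 of those longer half-lives, so the clock has nearly finished, and what matters next is where E went besides J. The steps thought possible also include E ⇌ X, with X going on to G and Z, and Z to D and Q, but the runs report J and none of these species.

The rule gives 66.7% for alpha, 97.2% for gamma and 26.5% for zeta.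

The forecast names gamma, with 67%, 92% and 27% for alpha, gamma and zeta. Its gamma stands below my reckoning, and its own words are “shade gamma down and widen its range”.

    E + X → G (k = 7.90 × 10⁻⁴ L mol⁻¹ s⁻¹, Ea = 82.0 kJ mol⁻¹)
    L + X ⇌ Z (K = 1.20 L mol⁻¹, k = 9.70 × 10⁻⁴ L mol⁻¹ s⁻¹, Ea = 79.0 kJ mol⁻¹, ΔH = 44.0 kJ mol⁻¹)
    E + L → J (k = 0.00110 L mol⁻¹ s⁻¹, Ea = 84.0 kJ mol⁻¹)
    E ⇌ X (K = 0.380, k = 4.80 × 10⁻⁴ s⁻¹, Ea = 128 kJ mol⁻¹, ΔH = −30.0 kJ mol⁻¹)
    L + Z → Q (k = 0.00180 L mol⁻¹ s⁻¹, Ea = 84.0 kJ mol⁻¹)
    Z → D (k = 0.00430 s⁻¹, Ea = 104 kJ mol⁻¹)
    (constants at 110 °C)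

Gamma leads at 82.8%, which is 9.2 percentage points under the forecast and 14 points under the clock, while alpha gives 63.7% against a clock of 66.7% and zeta gives 28.4% against a clock of 26.5%. Gamma has converted 97.8% of its E and reaches 85.1% at 120 min, level with alpha's 85.5%; at the start of alpha the forward step from E to X runs at 0.218 of the rate of E + L → J. The clock constant, unchanged, reckons 34.1% for a neighbour of alpha charged with 0.80 M of L, and that flask gives 32.9%.

Readings and results were generated by integration with constants of no real substance.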